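(The earlier runs and the new flask stem from a simulated flask with made-up constants; scatter was added.)

I read this flask at 8.0 min, so I ask which clocks have finished by then.

| flask | left-handed substrate | right-handed substrate | coupling partner | remark | time |
|---|---|---|---|---|---|
| autumn | 0.033 M | 0.033 M | 0.80 equiv (fed, over 15 s) | run made earlier; the fed solution adds 1.0 times the starting volume |  |
| winter | 0.050 M | 0.050 M | 0.80 equiv (fed, over 15 s) | run made earlier; the fed solution adds 1.0 times the starting volume |  |
| summer | 0.066 M | 0.066 M | 0.40 equiv (fed, over 15 s) | run made earlier; the fed solution adds 1.0 times the starting volume |  |
| flask | 0.066 M | 0.066 M | 0.800 equiv (fed, over 15 s) | the fed solution adds 1.0 times the starting volume | 8.0 min |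

| run | time / min | left-handed product / % | right-handed substrate / % |
|---|---|---|---|
| autumn | 0.333 | 20.2 | 37.7 |
| autumn | 1.00 | 25.7 | 35.2 |
| autumn | 1.50 | 25.2 | 34.1 |
| autumn | 2.50 | 24.8 | 35.8 |
| autumn | 4.00 | 26.4 | 34.7 |
| autumn | 5.00 | 24.1 | 36.3 |
| winter | 0.833 | 25.4 | 33.8 |
| winter | 1.50 | 23.8 | 34.6 |
| winter | 2.50 | 25.3 | 35.5 |
| winter | 3.00 | 26.1 | 35.0 |
| winter | 4.00 | 22.7 | 35.8 |
| winter | 5.00 | 24.6 | 35.9 |
| summer | 0.417 | 13.0 | 42.0 |
| summer | 1.33 | 12.6 | 43.4 |
| summer | 2.00 | 12.3 | 41.3 |
| summer | 3.00 | 13.9 | 43.7 |
| summer | 5.00 | 12.1 | 40.9 |

(readings scatter by 1 percentage point)

- coupling partner is single-handed; left-handed substrate and right-handed substrate are mirror images of each other, charged as a racemate, each of them at the stated concentration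
- every charge counts on the volume at the start, and the solution that is fed holds the whole dose
- the reaction counts as stopped when no species that holds the left-handed substrate and right-handed substrate together changes by six tenths of a point or more over the second half of the time
- the handed part of coupling partner does not stay in what it makes, so the products of the two hands are mirror images too

* the state of affairs at 8.0 min: stopped, and by what, or still going (all of the left-handed substrate has reacted / it is still moving / the coupling partner has run out first)
* the left-handed product standing at 8.0 min, as a percentage of the left-handed substrate and right-handed substrate together charged
* the right-handed substrate standing at 8.0 min, as a percentage of the left-handed substrate and right-handed substrate together charged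
* amount of left-handed product if the flask were left three thousand times as long, in percent of the left-handed substrate and right-handed substrate together charged

The first clock is the feed, 15 s. Next comes the coupling. The autumn run shows 20.2% left-handed product at 0.333 min and 25.7% at 1.00 min, then no trend. This flask starts at twice the autumn concentration, and its reading comes 8.00 times later than that autumn reading at 1.00 min. The last clock I look for is drift. Winter goes from 25.4% to 24.6%, which is within the scatter of 1 percentage point. Winter's mean readings are 24.7% left-handed product and 35.1% right-handed substrate. So the winter readings put the substrate consumed at 39.6%, against 40.0% that its partner can take. I therefore take the coupling partner as the limiting reagent in this flask too.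

What remains is the split. Suppose both steps are first order in each reactant. Then [coupling partner] cancels from the ratio of the two rates, and integrating that ratio gives r = q^s. Here r and q are the fractions left of the left-handed and right-handed substrate. The exponent s, the ratio of the two rate constants, is the selectivity factor. Winter's readings give s = 1.92. If each partner takes one substrate and its whole charge reacts, the balance adds r + q = 2 minus the equivalents. I start from q = 0.726 and take one Newton step, which gives q = 0.699. For this flask I therefore commit to 34.9% right-handed substrate and 24.9% left-handed product, unchanged after the very long wait.

The forecast says the coupling partner has run out first, with 24.9% left-handed product, 35.1% right-handed substrate and 24.9% left-handed product after the long wait, and holds that “The unequal plateau is therefore kinetic”, which is kinetic control.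

In the flask, the coupling partner has run out first: 0% of its charge stands at 8.00 min, with 24.6% left-handed product and 34.6% right-handed substrate, and the long wait gives 24.6% left-handed product.

    coupling partner + right-handed substrate → right-handed product (k = 3.24 L mol⁻¹ s⁻¹)
    coupling partner + left-handed substrate → left-handed product (k = 5.99 L mol⁻¹ s⁻¹)

The neighbouring flask takes 0.480 equiv of coupling partner, with the other charges and the time held. The same reckoning with s = 1.92 starts from q = 0.836, and one Newton step gives q = 0.826. That means 41.3% right-handed substrate and 15.4% left-handed product. At 8.00 min that flask holds 41.1% right-handed substrate, 15.1% left-handed product and 0% of its coupling partner.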